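The acetal protecting groups come off last. Ring C is then cut at O1–C8a and C4–C4a. These are the only bonds between ring C and ring A, they end on neighbouring ring A carbons, and the C5 oxygen sits beside C4a. Ring A can therefore enter as a C4a≡C8a aryne that takes oxygen at C8a and the acyl carbon at C4a.
The partner (O1, C2, C3, C4 and ring B) is an anti α,β-dihydroxy acid held as a butane-2,3-diacetal lactone. It is cut at C2–C3 into O-MOM-vanillin and a chiral glycolate enolate.
The aryne precursor goes back through an ortho-silylaryl triflate, an aryl carbamate and 2-(1,1-dimethylallyl)phloroglucinol to the prenyl ether of phloroglucinol, with the C6 side chain set by Claisen rearrangement.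
Forward: rings A and B are bought, ring A is dressed in six steps, an aldol addition makes C2–C3, the aryne annulation closes ring C, and one acid treatment gives the target.
Stereochemistry: (S)-3-chloropropane-1,2-diol fixes the two acetal centres of the glycolate. These steer the anti aldol addition that sets C3 (R) and C2 (R), and the annulation breaks no bond at either centre, so the 2,3-trans array arrives intact.

Key step: step 13

Assumption: flavanone numbering (O1, C2, C3, C4, C4a, C5–C8, C8a) is used for all ring A and ring C atoms, and the enolate of the (5S,6S)-dioxanone is taken to react on the face away from its axial 5-methoxy group, as in its known alkylations and aldol additions.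

Step 1
Reactants: 1 phloroglucinol (benzene-1,3,5-triol, anhydrous); 2 prenyl bromide (1-bromo-3-methylbut-2-ene)
Product: 3 5-[(3-methylbut-2-en-1-yl)oxy]benzene-1,3-diol
Conditions: K2CO3, DMF, 0 °C → rt; 1 in threefold excess
Reagents that add atoms: none
Why: Williamson ether synthesis, in which the phenoxide is alkylated at oxygen in the dipolar aprotic solvent and the excess of the water-soluble triol should hold the reaction at the monoether.

Step 2
Reactants: 3 5-[(3-methylbut-2-en-1-yl)oxy]benzene-1,3-diol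
Product: 5 2-(2-methylbut-3-en-2-yl)benzene-1,3,5-triol, via ortho-dienone 4 (not isolated)
Conditions: PhNEt2, 190 °C, argon, sealed tube
Reagents that add atoms: none
Why: Aromatic Claisen rearrangement, in which the [3,3] shift inverts the prenyl group and places it as the 1,1-dimethylallyl group on one of two equivalent ortho carbons, and dienone 4 should enolise (acidic OH groups, amine solvent) faster than it can pass the group on to the para carbon by a Cope shift.

Step 3
Reactants: 5 2-(2-methylbut-3-en-2-yl)benzene-1,3,5-triol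
Product: 6 3,5-dihydroxy-4-(2-methylbut-3-en-2-yl)phenyl propan-2-ylcarbamate
Conditions: iPrNCO (1.0 equiv), Et3N (cat.), THF, 0 °C → rt
Reagents that add atoms: isopropyl isocyanate, CC(C)N=C=O
Why: Base-catalysed addition of a phenol to an isocyanate, in which the two hydroxyls next to the quaternary carbon are shielded as in a 2-tert-alkylphenol, so one equivalent should go to the open hydroxyl para to the side chain.

Step 4
Reactants: 6 3,5-dihydroxy-4-(2-methylbut-3-en-2-yl)phenyl propan-2-ylcarbamate
Product: 7 3,5-bis(methoxymethoxy)-4-(2-methylbut-3-en-2-yl)phenyl propan-2-ylcarbamate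
Conditions: MOMCl, iPr2NEt, CH2Cl2, 0 → 40 °C
Reagents that add atoms: chloromethyl methyl ether (MOMCl), COCCl
Why: Standard O-alkylation of phenols with a chloromethyl ether under a tertiary amine base, which is too weak to trigger E1cB loss of isocyanate from the N–H carbamate.

Step 5
Reactants: 7 3,5-bis(methoxymethoxy)-4-(2-methylbut-3-en-2-yl)phenyl propan-2-ylcarbamate
Product: 11 3,5-bis(methoxymethoxy)-4-(2-methylbut-3-en-2-yl)-2-(trimethylsilyl)phenyl propan-2-ylcarbamate, via N-silyl carbamate 8 (not isolated), via aryllithium 9 (not isolated), via C-silylated N-silyl carbamate 10 (not isolated)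
Conditions: TBSOTf, TMEDA, Et2O, 0 °C → rt; n-BuLi (2 equiv), TMEDA, −78 °C; TMSCl, −78 °C → rt; aq NaHSO4
Reagents that add atoms: chlorotrimethylsilane (TMSCl), C[Si](C)(C)Cl
Why: Directed ortho-metalation of an aryl carbamate masked in situ at nitrogen, in which the only two ring C–H positions are equivalent and each lies between the carbamate and a MOM ether that both guide lithium there, while the alkene carries no allylic hydrogen.

Step 6
Reactants: 11 3,5-bis(methoxymethoxy)-4-(2-methylbut-3-en-2-yl)-2-(trimethylsilyl)phenyl propan-2-ylcarbamate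
Product: 13 3,5-bis(methoxymethoxy)-4-(2-methylbut-3-en-2-yl)-2-(trimethylsilyl)phenyl trifluoromethanesulfonate, via silylphenol 12 (not isolated)
Conditions: DBU, Et2NH, MeCN, 40 °C; then PhNTf2, rt
Reagents that add atoms: N-phenylbis(trifluoromethanesulfonimide) (PhNTf2), O=S(=O)(N(c1ccccc1)S(=O)(=O)C(F)(F)F)C(F)(F)F
Why: E1cB cleavage of the N–H carbamate (the isocyanate is taken up by Et2NH) followed by O-triflation of the phenoxide in the same flask, the established last stage in making ortho-silylaryl triflates.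

Step 7
Reactants: 14 (S)-3-chloropropane-1,2-diol; 15 butane-2,3-dione
Product: 16 (2S,3S,5S)-5-(chloromethyl)-2,3-dimethoxy-2,3-dimethyl-1,4-dioxane
Conditions: HC(OMe)3, camphorsulfonic acid (cat.), MeOH, reflux
Reagents that add atoms: methanol, CO
Why: Butane-2,3-diacetal formation under thermodynamic control, in which two anomeric effects place both methoxy groups axial and the chloromethyl group goes equatorial, so the carbinol centre of 14 fixes both new acetal centres as S.

Step 8
Reactants: 16 (2S,3S,5S)-5-(chloromethyl)-2,3-dimethoxy-2,3-dimethyl-1,4-dioxane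
Product: 17 (2S,3S)-2,3-dimethoxy-2,3-dimethyl-5-methylidene-1,4-dioxane
Conditions: KOtBu, THF, reflux
Reagents that add atoms: none
Why: E2 dehydrochlorination with a hindered alkoxide gives the exocyclic enol ether, which erases the original stereocentre and leaves the chirality stored in the two acetal carbons.

Step 9
Reactants: 17 (2S,3S)-2,3-dimethoxy-2,3-dimethyl-5-methylidene-1,4-dioxane
Product: 18 (5S,6S)-5,6-dimethoxy-5,6-dimethyl-1,4-dioxan-2-one
Conditions: O3, CH2Cl2, −78 °C; then Me2S, −78 °C → rt
Reagents that add atoms: ozone, [O-][O+]=O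
Why: Ozonolysis with reductive work-up cleaves the electron-rich 1,1-disubstituted enol ether to the lactone carbonyl without touching the acetal centres.

Step 10
Reactants: 19 vanillin (4-hydroxy-3-methoxybenzaldehyde)
Product: 20 3-methoxy-4-(methoxymethoxy)benzaldehyde
Conditions: MOMCl, iPr2NEt, CH2Cl2, 0 °C → rt
Reagents that add atoms: chloromethyl methyl ether (MOMCl), COCCl
Why: Routine MOM protection of an acidic, unhindered phenol, needed so that no proton source enters the enolate and aryne steps.

Step 11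
Reactants: 18 (5S,6S)-5,6-dimethoxy-5,6-dimethyl-1,4-dioxan-2-one; 20 3-methoxy-4-(methoxymethoxy)benzaldehyde
Product: 22 (3R,5S,6S)-3-{(R)-hydroxy[3-methoxy-4-(methoxymethoxy)phenyl]methyl}-5,6-dimethoxy-5,6-dimethyl-1,4-dioxan-2-one, via lithium enolate 21 (not isolated)
Conditions: LiN(SiMe3)2, THF, −78 °C; then 20, −78 °C, short contact time; AcOH, −78 °C
Reagents that add atoms: none
Why: Lithium enolate aldol addition through a Zimmerman–Traxler chair, in which the ring-locked E-enolate gives the anti adduct, the aldehyde arrives on the face away from the axial 5-methoxy group so that C3 and the carbinol carbon both become R, and the cold acidic quench forestalls retro-aldol equilibration.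

Step 12
Reactants: 22 (3R,5S,6S)-3-{(R)-hydroxy[3-methoxy-4-(methoxymethoxy)phenyl]methyl}-5,6-dimethoxy-5,6-dimethyl-1,4-dioxan-2-one
Product: 23 (3R,5S,6S)-5,6-dimethoxy-3-{(R)-[3-methoxy-4-(methoxymethoxy)phenyl][(trimethylsilyl)oxy]methyl}-5,6-dimethyl-1,4-dioxan-2-one
Conditions: TMSCl, imidazole, CH2Cl2, 0 °C
Reagents that add atoms: chlorotrimethylsilane (TMSCl), C[Si](C)(C)Cl
Why: Mild silylation of a secondary alcohol under near-neutral conditions stores the benzylic oxygen as a proton-free, fluoride-labile alkoxide equivalent without risk of retro-aldol cleavage.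

Step 13
Reactants: 13 3,5-bis(methoxymethoxy)-4-(2-methylbut-3-en-2-yl)-2-(trimethylsilyl)phenyl trifluoromethanesulfonate; 23 (3R,5S,6S)-5,6-dimethoxy-3-{(R)-[3-methoxy-4-(methoxymethoxy)phenyl][(trimethylsilyl)oxy]methyl}-5,6-dimethyl-1,4-dioxan-2-one
Product: 27 (2R,3R)-3-{[(2S)-2-methoxy-3-oxobutan-2-yl]oxy}-2-[3-methoxy-4-(methoxymethoxy)phenyl]-5,7-bis(methoxymethoxy)-6-(2-methylbut-3-en-2-yl)-2,3-dihydro-4H-chromen-4-one, via alkoxide 24 (not isolated), via aryne 25 (not isolated), via aryl anion 26 (not isolated)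
Conditions: Bu4N[Ph3SiF2] (TBAT, 1.1 equiv), 13 (1.2 equiv), 4 Å molecular sieves, THF, 0 °C → rt
Reagents that add atoms: none
Why: Proposed new method: fluoride unmasks alkoxide 24 from the silyl ether and, by 1,2-elimination of the silyl and triflate groups, aryne 25 from 13; 24 adds to C8a, aryl anion 26 (charge on C4a) attacks the lactone carbonyl in a 6-exo-trig closure of ring C, and the tetrahedral adduct collapses with opening of the dioxanone and loss of methoxide, leaving O3 as an acid-labile mixed ketal. The closest known reaction type is the fluoride-triggered annulation of arynes with salicylate esters to xanthones (O-arylation, then acylation of the aryl anion), which has not been extended to an aliphatic β-hydroxy ester or lactone. The σ-withdrawing oxygen on C5 bends the aryne so that C8a is the more linear, more electrophilic terminus and the developing carbanion sits on C4a beside that oxygen, and C8a, flanked only by C8–H, is also the more open end. No stereocentre is created, and since all four bonds at C2 and at C3 survive, the (2R,3R) array of 23 passes unchanged into 27. Ring closure has to be faster than proton capture by 26, which the proton-free medium secures (silyl ether in place of the alcohol, anhydrous TBAT, THF instead of MeCN, an activated lactone as acyl group), and O-arylation has to be faster than retro-aldol cleavage of 24, which should be slowed because the equatorial C3–C bond lies close to the plane of the lactone carbonyl and overlaps poorly with its π* orbital. With about one equivalent of fluoride the released methoxide is consumed by the trimethylsilyl group of the next molecule of 13 or 23, so no strong base should remain to open or epimerise ring C.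

Step 14
Reactants: 27 (2R,3R)-3-{[(2S)-2-methoxy-3-oxobutan-2-yl]oxy}-2-[3-methoxy-4-(methoxymethoxy)phenyl]-5,7-bis(methoxymethoxy)-6-(2-methylbut-3-en-2-yl)-2,3-dihydro-4H-chromen-4-one
Product: 28 (2R,3R)-3,5,7-trihydroxy-2-(4-hydroxy-3-methoxyphenyl)-6-(2-methylbut-3-en-2-yl)-2,3-dihydro-4H-chromen-4-one (CNP0565756.1)
Conditions: HCl (1.25 M in MeOH), 40 °C
Reagents that add atoms: none
Why: Acid-catalysed transacetalisation in methanol removes the three aryl MOM ethers and the still more labile 3-O ketal, while dilute HCl at this temperature should be too weak to protonate the monosubstituted alkene and touches no stereocentre.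

Compound list
1 | phloroglucinol (benzene-1,3,5-triol) | Oc1cc(O)cc(O)c1 | starting material
2 | prenyl bromide (1-bromo-3-methylbut-2-ene) | CC(C)=CCBr | starting material
3 | 5-[(3-methylbut-2-en-1-yl)oxy]benzene-1,3-diol | CC(C)=CCOc1cc(O)cc(O)c1 | intermediate
4 | 3,5-dihydroxy-6-(2-methylbut-3-en-2-yl)cyclohexa-2,4-dien-1-one (ortho-dienone, not isolated) | C=CC(C)(C)C1C(=O)C=C(O)C=C1O | intermediate
5 | 2-(2-methylbut-3-en-2-yl)benzene-1,3,5-triol | C=CC(C)(C)c1c(O)cc(O)cc1O | intermediate
6 | 3,5-dihydroxy-4-(2-methylbut-3-en-2-yl)phenyl propan-2-ylcarbamate | C=CC(C)(C)c1c(O)cc(OC(=O)NC(C)C)cc1O | intermediate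
7 | 3,5-bis(methoxymethoxy)-4-(2-methylbut-3-en-2-yl)phenyl propan-2-ylcarbamate | C=CC(C)(C)c1c(OCOC)cc(OC(=O)NC(C)C)cc1OCOC | intermediate
8 | 3,5-bis(methoxymethoxy)-4-(2-methylbut-3-en-2-yl)phenyl N-(tert-butyldimethylsilyl)-N-(propan-2-yl)carbamate (not isolated) | C=CC(C)(C)c1c(OCOC)cc(OC(=O)N(C(C)C)[Si](C)(C)C(C)(C)C)cc1OCOC | intermediate
9 | 2-lithio derivative of 8 (not isolated) | [Li]c1c(OC(=O)N(C(C)C)[Si](C)(C)C(C)(C)C)cc(OCOC)c(C(C)(C)C=C)c1OCOC | intermediate
10 | 3,5-bis(methoxymethoxy)-4-(2-methylbut-3-en-2-yl)-2-(trimethylsilyl)phenyl N-(tert-butyldimethylsilyl)-N-(propan-2-yl)carbamate (not isolated) | C=CC(C)(C)c1c(OCOC)cc(OC(=O)N(C(C)C)[Si](C)(C)C(C)(C)C)c([Si](C)(C)C)c1OCOC | intermediate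
11 | 3,5-bis(methoxymethoxy)-4-(2-methylbut-3-en-2-yl)-2-(trimethylsilyl)phenyl propan-2-ylcarbamate | C=CC(C)(C)c1c(OCOC)cc(OC(=O)NC(C)C)c([Si](C)(C)C)c1OCOC | intermediate
12 | 3,5-bis(methoxymethoxy)-4-(2-methylbut-3-en-2-yl)-2-(trimethylsilyl)phenol (not isolated) | C=CC(C)(C)c1c(OCOC)cc(O)c([Si](C)(C)C)c1OCOC | intermediate
13 | 3,5-bis(methoxymethoxy)-4-(2-methylbut-3-en-2-yl)-2-(trimethylsilyl)phenyl trifluoromethanesulfonate | C=CC(C)(C)c1c(OCOC)cc(OS(=O)(=O)C(F)(F)F)c([Si](C)(C)C)c1OCOC | intermediate
14 | (S)-3-chloropropane-1,2-diol | OC[C@H](O)CCl | starting material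
15 | butane-2,3-dione | CC(=O)C(C)=O | starting material
16 | (2S,3S,5S)-5-(chloromethyl)-2,3-dimethoxy-2,3-dimethyl-1,4-dioxane | ClC[C@@H]1CO[C@](C)(OC)[C@@](C)(OC)O1 | intermediate
17 | (2S,3S)-2,3-dimethoxy-2,3-dimethyl-5-methylidene-1,4-dioxane | C=C1CO[C@](C)(OC)[C@@](C)(OC)O1 | intermediate
18 | (5S,6S)-5,6-dimethoxy-5,6-dimethyl-1,4-dioxan-2-one | O=C1CO[C@](C)(OC)[C@@](C)(OC)O1 | intermediate
19 | vanillin (4-hydroxy-3-methoxybenzaldehyde) | COc1cc(C=O)ccc1O | starting material
20 | 3-methoxy-4-(methoxymethoxy)benzaldehyde | COCOc1ccc(C=O)cc1OC | intermediate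
21 | lithium enolate of 18 (not isolated) | [Li]OC1=CO[C@](C)(OC)[C@@](C)(OC)O1 | intermediate
22 | (3R,5S,6S)-3-{(R)-hydroxy[3-methoxy-4-(methoxymethoxy)phenyl]methyl}-5,6-dimethoxy-5,6-dimethyl-1,4-dioxan-2-one | O=C1[C@@H]([C@H](O)c2ccc(OCOC)c(OC)c2)O[C@](C)(OC)[C@@](C)(OC)O1 | intermediate
23 | (3R,5S,6S)-5,6-dimethoxy-3-{(R)-[3-methoxy-4-(methoxymethoxy)phenyl][(trimethylsilyl)oxy]methyl}-5,6-dimethyl-1,4-dioxan-2-one | O=C1[C@@H]([C@H](O[Si](C)(C)C)c2ccc(OCOC)c(OC)c2)O[C@](C)(OC)[C@@](C)(OC)O1 | intermediate
24 | benzylic alkoxide of 22 (not isolated) | O=C1[C@@H]([C@H]([O-])c2ccc(OCOC)c(OC)c2)O[C@](C)(OC)[C@@](C)(OC)O1 | intermediate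
25 | 3,5-bis(methoxymethoxy)-4-(2-methylbut-3-en-2-yl)benzyne, triple bond C4a≡C8a (not isolated) | C1#CC(OCOC)=C(C(C)(C)C=C)C(OCOC)=C1 | intermediate
26 | O-arylated lactone with the carbanion on C4a (not isolated) | O=C1[C@@H]([C@H](Oc2cc(OCOC)c(C(C)(C)C=C)c(OCOC)[c-]2)c2ccc(OCOC)c(OC)c2)O[C@](C)(OC)[C@@](C)(OC)O1 | intermediate
27 | (2R,3R)-3-{[(2S)-2-methoxy-3-oxobutan-2-yl]oxy}-2-[3-methoxy-4-(methoxymethoxy)phenyl]-5,7-bis(methoxymethoxy)-6-(2-methylbut-3-en-2-yl)-2,3-dihydro-4H-chromen-4-one | C=CC(C)(C)c1c(OCOC)cc2c(c1OCOC)C(=O)[C@H](O[C@](C)(OC)C(C)=O)[C@@H](c1ccc(OCOC)c(OC)c1)O2 | intermediate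
28 | (2R,3R)-3,5,7-trihydroxy-2-(4-hydroxy-3-methoxyphenyl)-6-(2-methylbut-3-en-2-yl)-2,3-dihydro-4H-chromen-4-one | C=CC(C)(C)c1c(O)cc2c(c1O)C(=O)[C@H](O)[C@@H](c1ccc(O)c(OC)c1)O2 | target

Total step count: 14.
Longest linear sequence: 8 steps (steps 1–6, 13, 14). The lactone branch contributes 7 (steps 7–9, 11–14).

Steps most likely to fail

Step 13 (Proposed new method). The alkoxide may fragment by retro-aldol cleavage before it meets the short-lived aryne. The aryl anion may pick up a proton before it acylates, and ring C may be opened by base after closure. The fallback uses known chemistry and makes the two bonds one after the other, with O1–C2 instead of O1–C8a as the ring-closing bond. It sets out from 7 and 20 and comes back to the route at 28.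
- Aryllithium 9 is generated from 7 as in step 5 and quenched with N-methoxy-N-methylacetamide. This gives 2-acetyl-3,5-bis(methoxymethoxy)-4-(2-methylbut-3-en-2-yl)phenyl N-(tert-butyldimethylsilyl)-N-(propan-2-yl)carbamate F1.
- The aqueous NaHSO4 work-up removes the N-silyl group to give 2-acetyl-3,5-bis(methoxymethoxy)-4-(2-methylbut-3-en-2-yl)phenyl propan-2-ylcarbamate F2.
- KOH in EtOH strips the carbamate and condenses the methyl ketone with 20 (Claisen–Schmidt condensation). The product is (E)-1-[6-hydroxy-2,4-bis(methoxymethoxy)-3-(2-methylbut-3-en-2-yl)phenyl]-3-[3-methoxy-4-(methoxymethoxy)phenyl]prop-2-en-1-one F3.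
- NaH and MOMCl in DMF cap the chelated phenol to give (E)-3-[3-methoxy-4-(methoxymethoxy)phenyl]-1-[2,4,6-tris(methoxymethoxy)-3-(2-methylbut-3-en-2-yl)phenyl]prop-2-en-1-one F4.
- Juliá–Colonna epoxidation (poly-L-leucine, urea–H2O2, DBU, THF) attacks only the enone and should give [(2R,3S)-3-[3-methoxy-4-(methoxymethoxy)phenyl]oxiran-2-yl][2,4,6-tris(methoxymethoxy)-3-(2-methylbut-3-en-2-yl)phenyl]methanone F5.
- Methanolic HCl then removes the four MOM groups, and the freed phenol opens the epoxide at the benzylic carbon with inversion. This gives the 2,3-trans compound 28.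

Step 2. The side chain may move on by a Cope shift to the para carbon, where it arrives as a normal prenyl group. At the high temperature a flanking phenol may also cyclise onto the alkene. The fallback runs the rearrangement on a masked substrate with irreversible capture of the new phenol. It sets out from 3 and comes back at 5.
- Ac2O and pyridine convert 3 into 5-[(3-methylbut-2-en-1-yl)oxy]benzene-1,3-diyl diacetate F6.
- Heating F6 in Ac2O with NaOAc acetylates the phenol as soon as the [3,3] shift and enolisation produce it. This stops both follow-up processes and gives 2-(2-methylbut-3-en-2-yl)benzene-1,3,5-triyl triacetate F7.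
- K2CO3 in MeOH at 0 °C under argon returns 5.

Step 3. Carbamoylation may spread over the hindered hydroxyls as well (poor site selectivity, over-reaction). The fallback relays the differentiation through a very bulky silyl group, so that the carbamoylation itself needs no selectivity. It sets out from 5 and comes back at 7.
- tert-Butyldiphenylsilyl chloride (1 equiv) and imidazole in DMF at 0 °C should silylate only the open hydroxyl. The product is 5-[(tert-butyldiphenylsilyl)oxy]-2-(2-methylbut-3-en-2-yl)benzene-1,3-diol F8.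
- MOMCl and iPr2NEt give tert-butyl[3,5-bis(methoxymethoxy)-4-(2-methylbut-3-en-2-yl)phenoxy]diphenylsilane F9.
- Bu4NF in THF frees the symmetric 3,5-bis(methoxymethoxy)-4-(2-methylbut-3-en-2-yl)phenol F10.
- iPrNCO with catalytic Et3N converts this single phenol into 7.

Further compounds
F1 | step 13 | 2-acetyl-3,5-bis(methoxymethoxy)-4-(2-methylbut-3-en-2-yl)phenyl N-(tert-butyldimethylsilyl)-N-(propan-2-yl)carbamate | C=CC(C)(C)c1c(OCOC)cc(OC(=O)N(C(C)C)[Si](C)(C)C(C)(C)C)c(C(C)=O)c1OCOC
F2 | step 13 | 2-acetyl-3,5-bis(methoxymethoxy)-4-(2-methylbut-3-en-2-yl)phenyl propan-2-ylcarbamate | C=CC(C)(C)c1c(OCOC)cc(OC(=O)NC(C)C)c(C(C)=O)c1OCOC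
F3 | step 13 | (E)-1-[6-hydroxy-2,4-bis(methoxymethoxy)-3-(2-methylbut-3-en-2-yl)phenyl]-3-[3-methoxy-4-(methoxymethoxy)phenyl]prop-2-en-1-one | C=CC(C)(C)c1c(OCOC)cc(O)c(C(=O)/C=C/c2ccc(OCOC)c(OC)c2)c1OCOC
F4 | step 13 | (E)-3-[3-methoxy-4-(methoxymethoxy)phenyl]-1-[2,4,6-tris(methoxymethoxy)-3-(2-methylbut-3-en-2-yl)phenyl]prop-2-en-1-one | C=CC(C)(C)c1c(OCOC)cc(OCOC)c(C(=O)/C=C/c2ccc(OCOC)c(OC)c2)c1OCOC
F5 | step 13 | [(2R,3S)-3-[3-methoxy-4-(methoxymethoxy)phenyl]oxiran-2-yl][2,4,6-tris(methoxymethoxy)-3-(2-methylbut-3-en-2-yl)phenyl]methanone | C=CC(C)(C)c1c(OCOC)cc(OCOC)c(C(=O)[C@@H]2O[C@H]2c3ccc(OCOC)c(OC)c3)c1OCOC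
F6 | step 2 | 5-[(3-methylbut-2-en-1-yl)oxy]benzene-1,3-diyl diacetate | CC(C)=CCOc1cc(OC(C)=O)cc(OC(C)=O)c1
F7 | step 2 | 2-(2-methylbut-3-en-2-yl)benzene-1,3,5-triyl triacetate | C=CC(C)(C)c1c(OC(C)=O)cc(OC(C)=O)cc1OC(C)=O
F8 | step 3 | 5-[(tert-butyldiphenylsilyl)oxy]-2-(2-methylbut-3-en-2-yl)benzene-1,3-diol | C=CC(C)(C)c1c(O)cc(O[Si](c2ccccc2)(c2ccccc2)C(C)(C)C)cc1O
F9 | step 3 | tert-butyl[3,5-bis(methoxymethoxy)-4-(2-methylbut-3-en-2-yl)phenoxy]diphenylsilane | C=CC(C)(C)c1c(OCOC)cc(O[Si](c2ccccc2)(c2ccccc2)C(C)(C)C)cc1OCOC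
F10 | step 3 | 3,5-bis(methoxymethoxy)-4-(2-methylbut-3-en-2-yl)phenol | C=CC(C)(C)c1c(OCOC)cc(O)cc1OCOC
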